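In the midnight run, the share of the charge that read as neither substrate nor first product gained 7.6 percentage points between 4.00 min and 8.00 min, but from then to 12.0 min it gained 1.5 points, which is less, with a scatter of 0.5 points on each reading.

the same everywhere: substrate 10 mM
- midnight: reagent 1.1 equiv; capture agent 6.7 mM; run made earlier
- spring: reagent 1.1 equiv; capture agent 15 mM; run made earlier
- autumn: reagent 2.2 equiv; capture agent 10 mM; run made earlier
- flask: reagent 1.10 equiv; capture agent 10.0 mM; time 10 min

- midnight (time / min: substrate / %, first product / %): 1.50: 54.7, 32.0; 4.00: 37.9, 33.7; 8.00: 29.7, 34.3; 12.0: 29.9, 32.6
- spring (time / min: substrate / %, first product / %): 1.50: 54.2, 31.7; 4.00: 35.7, 34.5; 8.00: 30.3, 33.2; 12.0: 29.9, 32.9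
- autumn (time / min: substrate / %, first product / %): 1.00: 40.8, 34.1; 2.00: 21.8, 30.5; 5.00: 8.3, 16.9; 12.0: 2.4, 7.1

(each reading ± 0.5 percentage points)



* the substrate standing at 10 min, as a percentage of the substrate charged
* the first product standing at 10 min, as a percentage of the substrate charged
* the double product standing at 10 min, as a percentage of the substrate charged
* the triple product standing at 10 min, as a percentage of the substrate charged

The flask repeats the midnight and spring charges of substrate and reagent, with c(capture agent) between theirs, and its time falls between their last two readings. Those readings average 29.9% substrate and 33.2% first product, which leaves 36.8%. I called this the remainder, the charge less substrate less first product.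

My first estimate put the whole remainder down as double product. The objection was triple product, but the reagent ledger answers it. First product holds one reagent and the remainder at least two, so the readings account for 107% of the substrate charge, against 1.1 equiv supplied. Reagent is the limiting reagent, and on this reckoning from scattered readings I expected triple product, with one reagent more, to stay within that small gap.

The second objection stayed. Substrate at 12.0 min read 29.9% with 6.7 mM of capture agent and 29.9% with 15 mM, yet these readings stop at first product, and anything taken from double product still counts in the remainder. Making double product was slowing, as the two gains show, while a loss from it need not slow with reagent, so the comparison could drift towards loss. I therefore committed to the remainder as a ceiling on double plus triple product, with double product possibly well below it, by an amount I could not size.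

The forecast gave 29.9% substrate, 33.2% first product, 35.9% double product and 1% triple product, “leaving about 37% for double plus triple”. Its double product stood close under my ceiling, and I expected less.

The flask gave 29.5% substrate, 33.2% first product, 30.3% double product and 0.437% triple product.

    reagent + double product → triple product (k = 0.0220 /M/s)
    reagent + first product → double product (k = 1.00 /M/s)
    double product + capture agent → trapped intermediate (k = 0.0460 /M/s)
    substrate + reagent → first product (k = 0.880 /M/s)

In the flask, trapped intermediate stood at 6.50% after 10.0 min, and the remainder read from the earlier runs, less the flask's double and triple product, leaves 6 points. In the neighbour flask charged with 1.90 equiv of reagent, the remainder was 78.5%, made up of 63.0% double product, 2.49% triple product and 12.9% trapped intermediate.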